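**Strategy.** The oxolane ring (O11–C10–C9–C1–C12 of the 11-oxabicyclo[7.3.0]dodecene core) is disconnected into a ketone, C10=O11, and a 2-acylallyl unit, C9–C1–C12. This works because C2, the methylidene-bearing ring carbon on C1, can be carried as an acetyl carbonyl. One operation joins allylic bromide 7 with the L-erythrulose-derived ketone 10: indium-mediated γ-allylation forms C9–C10, and the tertiary alkoxide then closes O11–C12 by 5-endo oxa-Michael addition, setting C9, C10 and C1. The dioxolane of 10 directs the ketone face and is later cut down to the acyloxymethyl arm. (S)-Linalool supplies the tertiary carbinol, and metathesis closes the nine-membered ring.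

Key step: step 7

Remark: (S)-(+)-linalool of high enantiomeric purity, L-erythrulose and diethyl (3-methylbut-2-en-1-yl)phosphonate are taken as catalogue chemicals; atom numbers in the text follow the 11-oxabicyclo[7.3.0]dodecene core (C1 and C9 ring fusion, C2 methylidene carbon, C6 carbinol, C10 quaternary ether carbon, O11, C12 ring OCH2).

Step 1
Reactants: 1 (S)-(+)-linalool
Product: 2 (3S)-3,7-dimethyl-3-(triethylsilyloxy)octa-1,6-diene
Conditions: Et3SiOTf, 2,6-lutidine, CH2Cl2, −78 to 0 °C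
Reagents that add atoms: triethylsilyl trifluoromethanesulfonate, CC[Si](CC)(CC)OS(=O)(=O)C(F)(F)F
Why: Silyl ether formation with the reactive silyl triflate masks the tertiary hydroxyl, which would otherwise trap the aldehyde of step 2 as a lactol, and touches no stereocentre.

Step 2
Reactants: 2 (3S)-3,7-dimethyl-3-(triethylsilyloxy)octa-1,6-diene
Product: 4 (4S)-4-methyl-4-(triethylsilyloxy)hex-5-enal, via ozonide 3 (not isolated)
Conditions: O3, CH2Cl2, −78 °C, Sudan red 7B as end-point indicator; then PPh3, −78 to 25 °C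
Reagents that add atoms: ozone, [O-][O+]=O
Why: Chemoselective ozonolysis should cleave the electron-rich trisubstituted alkene well before the vinyl group flanked by the quaternary silyloxy carbon, and reductive work-up gives the aldehyde.

Step 3
Reactants: 4 (4S)-4-methyl-4-(triethylsilyloxy)hex-5-enal; 5 methyl vinyl ketone
Product: 6 (7S)-4-hydroxy-7-methyl-3-methylidene-7-(triethylsilyloxy)non-8-en-2-one (both C4 epimers)
Conditions: DABCO (0.3 equiv), THF, 25 °C
Reagents that add atoms: none
Why: Morita–Baylis–Hillman reaction of an unhindered aliphatic aldehyde with an alkyl vinyl ketone; the new carbinol centre is formed as a mixture, which does not matter because it becomes sp2 in step 4.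

Step 4
Reactants: 6 (7S)-4-hydroxy-7-methyl-3-methylidene-7-(triethylsilyloxy)non-8-en-2-one
Product: 7 (3Z,7S)-3-(bromomethyl)-7-methyl-7-(triethylsilyloxy)nona-3,8-dien-2-one
Conditions: NBS, Me2S, CH2Cl2, 0 to 25 °C
Reagents that add atoms: N-bromosuccinimide, O=C1CCC(=O)N1Br
Why: Corey–Kim-type activation of the allylic alcohol and SN2' delivery of bromide should give the thermodynamically preferred (Z)-2-(bromomethyl)enone (chain trans to acetyl), the usual outcome for Baylis–Hillman alcohols.

Step 5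
Reactants: 8 L-erythrulose
Product: 9 3,4-O-isopropylidene-L-erythrulose
Conditions: 2,2-dimethoxypropane, TsOH·H2O (cat.), acetone, 25 °C
Reagents that add atoms: 2,2-dimethoxypropane, COC(C)(C)OC
Why: Acid-catalysed transketalisation takes the vicinal 3,4-diol as the five-membered dioxolane and leaves the primary hydroxyl next to the ketone free, without touching the stereocentre.

Step 6
Reactants: 9 3,4-O-isopropylidene-L-erythrulose
Product: 10 2-(tert-butyldimethylsilyloxy)-1-[(4S)-2,2-dimethyl-1,3-dioxolan-4-yl]ethan-1-one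
Conditions: t-BuMe2SiCl, imidazole, DMF, 0 to 25 °C
Reagents that add atoms: tert-butyldimethylsilyl chloride, CC(C)(C)[Si](C)(C)Cl
Why: Imidazole-assisted silylation of the primary alcohol gives a non-chelating ether, so that the ketone can later react under Felkin–Anh control and only one hydroxyl can cyclise in step 7.

Step 7
Reactants: 7 (3Z,7S)-3-(bromomethyl)-7-methyl-7-(triethylsilyloxy)nona-3,8-dien-2-one; 10 2-(tert-butyldimethylsilyloxy)-1-[(4S)-2,2-dimethyl-1,3-dioxolan-4-yl]ethan-1-one (1.5 equiv)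
Product: 13 1-[(3S,4S,5S)-5-[(tert-butyldimethylsilyloxy)methyl]-5-[(4S)-2,2-dimethyl-1,3-dioxolan-4-yl]-4-[(3S)-3-methyl-3-(triethylsilyloxy)pent-4-en-1-yl]oxolan-3-yl]ethan-1-one, via allylindium 11 (not isolated), via hydroxy enone 12 (not isolated)
Conditions: In powder, THF/H2O (1:1), 25 °C; then DBU, 25 °C
Reagents that add atoms: none
Why: Proposed new method: indium inserts into the allylic C–Br bond of 7 and the 2-acetylallylindium 11 adds through its γ-carbon to the electron-poor ketone 10 in a six-membered chair (Zimmerman–Traxler) transition state (C9–C10 bond), after which DBU turns the tertiary hydroxyl of 12 onto the CH2 terminus of the α-methylene ketone in an oxa-Michael addition (O11–C12 bond) and equilibrates the acetyl-bearing carbon; the closest known reaction types are the indium or zinc Barbier 2-carbonylallylation of ketones with Baylis–Hillman bromides (Dreiding–Schmidt type) and the zinc allylation/base-induced cyclisation of 2-(bromomethyl)vinyl sulfones with carbonyl compounds to 3-sulfonyloxolanes. The oxolane closes in the 5-endo-trig mode, which should be acceptable here because the acceptor carbon is an unsubstituted exocyclic methylene, the addition is reversible and the β-alkoxy ketone is the thermodynamic sink, the competing 5-exo hemiketal being only a reversible resting state. The quaternary C10 should be set by Felkin–Anh attack on the Re face, anti to the dioxolane C–O bond of 10 (non-chelating silyl ether, aqueous medium); C9 by the chair transition state with the dioxolanyl group equatorial and the γ-substituent of the (Z)-allylindium axial, which places the side chain cis to the dioxolanyl group; and C1 by thermodynamic protonation, with the acetyl trans to the side chain. The step needs γ- over α-attack of the allylindium, addition to 10 rather than to the enone carbonyl of a second molecule of 7, and ring closure by the tertiary hydroxyl alone; these should be secured by the intrinsic γ-selectivity of 2-carbonylallyl metals, by the higher electrophilicity of the α,α'-dioxygenated ketone used in excess, and by silyl or ketal protection of every other oxygen.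

Step 8
Reactants: 13 oxolane methyl ketone
Product: 15 1-[(3S,4S,5S)-5-[(tert-butyldimethylsilyloxy)methyl]-5-[(4S)-2,2-dimethyl-1,3-dioxolan-4-yl]-4-[(3S)-3-methyl-3-(triethylsilyloxy)pent-4-en-1-yl]oxolan-3-yl]ethenyl trifluoromethanesulfonate, via potassium enolate 14 (not isolated)
Conditions: KN(SiMe3)2, THF, −78 °C; then PhNTf2, −78 to 0 °C
Reagents that add atoms: N-phenylbis(trifluoromethanesulfonimide), O=S(=O)(N(c1ccccc1)S(=O)(=O)C(F)(F)F)C(F)(F)F
Why: Kinetic deprotonation at the unhindered methyl group and O-sulfonylation of the enolate (enol triflate formation) should avoid the ring-methine enolate, which could expel the ring oxygen by β-elimination.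

Step 9
Reactants: 15 enol triflate; 16 allyltributylstannane
Product: 17 tert-butyl{[(2S,3S,4R)-2-[(4S)-2,2-dimethyl-1,3-dioxolan-4-yl]-3-[(3S)-3-methyl-3-(triethylsilyloxy)pent-4-en-1-yl]-4-(penta-1,4-dien-2-yl)oxolan-2-yl]methoxy}dimethylsilane
Conditions: Pd(PPh3)4 (5 mol%), LiCl, THF, 65 °C
Reagents that add atoms: none
Why: Stille coupling of an enol triflate with an allylstannane (chloride-promoted) gives the 1,4-diene, in which the former acetyl methyl is now the exocyclic methylene and the allyl group supplies C3 and C4.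

Step 10
Reactants: 17 skipped diene bis-silyl ether
Product: 18 (3S)-5-[(2S,3S,4R)-2-[(4S)-2,2-dimethyl-1,3-dioxolan-4-yl]-2-(hydroxymethyl)-4-(penta-1,4-dien-2-yl)oxolan-3-yl]-3-methylpent-1-en-3-ol
Conditions: Bu4NF, THF, 0 to 40 °C
Reagents that add atoms: none
Why: Fluoride-induced desilylation removes both silyl ethers, freeing the tertiary allylic alcohol that a hindered vinyl carbinol needs for efficient metathesis, while the acetonide is inert.

Step 11
Reactants: 18 diene diol
Product: 19 (1R,4Z,6S,9S,10S)-10-[(4S)-2,2-dimethyl-1,3-dioxolan-4-yl]-10-(hydroxymethyl)-6-methyl-2-methylidene-11-oxabicyclo[7.3.0]dodec-4-en-6-ol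
Conditions: second-generation Hoveyda–Grubbs catalyst RuCl2(H2IMes)(=CH-C6H4-2-O-i-Pr) (10 mol%), 1,4-benzoquinone (20 mol%), toluene (1 mM), 80 °C, argon sparge
Reagents that add atoms: none
Why: Ring-closing metathesis of the two monosubstituted alkenes at high dilution should close the nine-membered ring, whose size enforces the Z alkene; no conjugated diene is present yet to offer a smaller ring, and the 1,1-disubstituted alkene is far less reactive.

Step 12
Reactants: 19 bicyclic diol
Product: 20 (1R,4Z,6S,9S,10R)-10-[(4S)-2,2-dimethyl-1,3-dioxolan-4-yl]-6-hydroxy-6-methyl-2-methylidene-11-oxabicyclo[7.3.0]dodec-4-ene-10-carbaldehyde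
Conditions: Dess–Martin periodinane, NaHCO3, CH2Cl2, 0 to 25 °C
Reagents that add atoms: none
Why: Dess–Martin oxidation converts the neopentyl primary alcohol into a non-enolisable aldehyde, and the tertiary alcohol cannot be oxidised.

Step 13
Reactants: 20 bicyclic aldehyde; 21 diethyl (3-methylbut-2-en-1-yl)phosphonate
Product: 22 (1R,4Z,6S,9S,10R)-10-[(4S)-2,2-dimethyl-1,3-dioxolan-4-yl]-6-methyl-2-methylidene-10-[(1E)-4-methylpenta-1,3-dien-1-yl]-11-oxabicyclo[7.3.0]dodec-4-en-6-ol
Conditions: 21 (3 equiv), n-BuLi, THF, −78 °C; then 20, −78 to 25 °C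
Reagents that add atoms: none
Why: Horner–Wadsworth–Emmons olefination with the lithiated allylic phosphonate, which reacts at its α-carbon, should give the (E)-alkene through the usual thermodynamic preference of the equilibrating adducts, with the excess anion covering the free hydroxyl.

Step 14
Reactants: 22 dienyl acetonide
Product: 23 (1S)-1-[(1R,4Z,6S,9S,10R)-6-hydroxy-6-methyl-2-methylidene-10-[(1E)-4-methylpenta-1,3-dien-1-yl]-11-oxabicyclo[7.3.0]dodec-4-en-10-yl]ethane-1,2-diol
Conditions: AcOH/THF/H2O (3:1:1), 25–35 °C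
Reagents that add atoms: none
Why: Mild ketal hydrolysis in aqueous acetic acid should remove the terminal acetonide faster than the weak acid can ionise the tertiary ether, whose cation is destabilised by the adjacent oxygenated carbon.

Step 15
Reactants: 23 triol
Product: 25 (1R,4Z,6S,9S,10R)-10-(hydroxymethyl)-6-methyl-2-methylidene-10-[(1E)-4-methylpenta-1,3-dien-1-yl]-11-oxabicyclo[7.3.0]dodec-4-en-6-ol, via aldehyde 24 (not isolated)
Conditions: NaIO4, THF/pH 7 phosphate buffer, 0 °C; then NaBH4, MeOH, 0 °C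
Reagents that add atoms: none
Why: Periodate glycol cleavage followed by borohydride reduction in the same flask turns the stereodirecting glycol into the hydroxymethyl arm; C10 has no α-hydrogen and cannot epimerise.

Step 16
Reactants: 25 primary alcohol; 26 nonadecanoic acid
Product: 27 [(1R,4Z,6S,9S,10R)-6-hydroxy-6-methyl-2-methylidene-10-[(1E)-4-methylpenta-1,3-dien-1-yl]-11-oxabicyclo[7.3.0]dodec-4-en-10-yl]methyl nonadecanoate (CNP0120482.1)
Conditions: EDC·HCl, DMAP, CH2Cl2, 0 to 25 °C
Reagents that add atoms: none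
Why: Steglich esterification should acylate the primary alcohol selectively, because the tertiary allylic alcohol is inert to carbodiimide/DMAP activation at this temperature.

**Compound list**

1 | (S)-(+)-linalool, (3S)-3,7-dimethylocta-1,6-dien-3-ol | C=C[C@@](C)(O)CCC=C(C)C | starting material
2 | (3S)-3,7-dimethyl-3-(triethylsilyloxy)octa-1,6-diene | C=C[C@@](C)(O[Si](CC)(CC)CC)CCC=C(C)C | intermediate
3 | ozonide, 3,3-dimethyl-5-[(3S)-3-methyl-3-(triethylsilyloxy)pent-4-en-1-yl]-1,2,4-trioxolane (both C5 epimers) | C=C[C@@](C)(O[Si](CC)(CC)CC)CCC1OOC(C)(C)O1 | intermediate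
4 | (4S)-4-methyl-4-(triethylsilyloxy)hex-5-enal | C=C[C@@](C)(O[Si](CC)(CC)CC)CCC=O | intermediate
5 | methyl vinyl ketone (but-3-en-2-one) | C=CC(C)=O | starting material
6 | (7S)-4-hydroxy-7-methyl-3-methylidene-7-(triethylsilyloxy)non-8-en-2-one (both C4 epimers) | C=C[C@@](C)(O[Si](CC)(CC)CC)CCC(O)C(=C)C(C)=O | intermediate
7 | (3Z,7S)-3-(bromomethyl)-7-methyl-7-(triethylsilyloxy)nona-3,8-dien-2-one | C=C[C@@](C)(O[Si](CC)(CC)CC)CC/C=C(\CBr)C(C)=O | intermediate
8 | L-erythrulose, (3S)-1,3,4-trihydroxybutan-2-one | OCC(=O)[C@@H](O)CO | starting material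
9 | 3,4-O-isopropylidene-L-erythrulose, 1-[(4S)-2,2-dimethyl-1,3-dioxolan-4-yl]-2-hydroxyethan-1-one | OCC(=O)[C@@H]1COC(C)(C)O1 | intermediate
10 | 2-(tert-butyldimethylsilyloxy)-1-[(4S)-2,2-dimethyl-1,3-dioxolan-4-yl]ethan-1-one | CC(C)(C)[Si](C)(C)OCC(=O)[C@@H]1COC(C)(C)O1 | intermediate
11 | [(2Z,6S)-2-acetyl-6-methyl-6-(triethylsilyloxy)octa-2,7-dien-1-yl]indium dibromide (simplest formulation of the allylindium species) | C=C[C@@](C)(O[Si](CC)(CC)CC)CC/C=C(\C[In](Br)Br)C(C)=O | intermediate
12 | (4S,5S)-6-(tert-butyldimethylsilyloxy)-5-[(4S)-2,2-dimethyl-1,3-dioxolan-4-yl]-5-hydroxy-3-methylidene-4-[(3S)-3-methyl-3-(triethylsilyloxy)pent-4-en-1-yl]hexan-2-one | C=C[C@@](C)(O[Si](CC)(CC)CC)CC[C@@H](C(=C)C(C)=O)[C@](O)(CO[Si](C)(C)C(C)(C)C)[C@@H]1COC(C)(C)O1 | intermediate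
13 | 1-[(3S,4S,5S)-5-[(tert-butyldimethylsilyloxy)methyl]-5-[(4S)-2,2-dimethyl-1,3-dioxolan-4-yl]-4-[(3S)-3-methyl-3-(triethylsilyloxy)pent-4-en-1-yl]oxolan-3-yl]ethan-1-one (side chain cis to dioxolanyl, acetyl trans to side chain) | C=C[C@@](C)(O[Si](CC)(CC)CC)CC[C@H]2[C@H](C(C)=O)CO[C@@]2(CO[Si](C)(C)C(C)(C)C)[C@@H]3COC(C)(C)O3 | intermediate
14 | potassium enolate of 13 (methyl-side enolate) | C=C[C@@](C)(O[Si](CC)(CC)CC)CC[C@H]2[C@H](C(=C)[O-])CO[C@@]2(CO[Si](C)(C)C(C)(C)C)[C@@H]3COC(C)(C)O3.[K+] | intermediate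
15 | 1-[(3S,4S,5S)-5-[(tert-butyldimethylsilyloxy)methyl]-5-[(4S)-2,2-dimethyl-1,3-dioxolan-4-yl]-4-[(3S)-3-methyl-3-(triethylsilyloxy)pent-4-en-1-yl]oxolan-3-yl]ethenyl trifluoromethanesulfonate | C=C[C@@](C)(O[Si](CC)(CC)CC)CC[C@H]2[C@H](C(=C)OS(=O)(=O)C(F)(F)F)CO[C@@]2(CO[Si](C)(C)C(C)(C)C)[C@@H]3COC(C)(C)O3 | intermediate
16 | allyltributylstannane | C=CC[Sn](CCCC)(CCCC)CCCC | starting material
17 | tert-butyl{[(2S,3S,4R)-2-[(4S)-2,2-dimethyl-1,3-dioxolan-4-yl]-3-[(3S)-3-methyl-3-(triethylsilyloxy)pent-4-en-1-yl]-4-(penta-1,4-dien-2-yl)oxolan-2-yl]methoxy}dimethylsilane | C=C[C@@](C)(O[Si](CC)(CC)CC)CC[C@H]2[C@H](C(=C)CC=C)CO[C@@]2(CO[Si](C)(C)C(C)(C)C)[C@@H]3COC(C)(C)O3 | intermediate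
18 | (3S)-5-[(2S,3S,4R)-2-[(4S)-2,2-dimethyl-1,3-dioxolan-4-yl]-2-(hydroxymethyl)-4-(penta-1,4-dien-2-yl)oxolan-3-yl]-3-methylpent-1-en-3-ol | C=C[C@@](C)(O)CC[C@H]2[C@H](C(=C)CC=C)CO[C@@]2(CO)[C@@H]3COC(C)(C)O3 | intermediate
19 | (1R,4Z,6S,9S,10S)-10-[(4S)-2,2-dimethyl-1,3-dioxolan-4-yl]-10-(hydroxymethyl)-6-methyl-2-methylidene-11-oxabicyclo[7.3.0]dodec-4-en-6-ol | C=C1C/C=C\[C@@](C)(O)CC[C@H]2[C@H]1CO[C@@]2(CO)[C@@H]3COC(C)(C)O3 | intermediate
20 | (1R,4Z,6S,9S,10R)-10-[(4S)-2,2-dimethyl-1,3-dioxolan-4-yl]-6-hydroxy-6-methyl-2-methylidene-11-oxabicyclo[7.3.0]dodec-4-ene-10-carbaldehyde | C=C1C/C=C\[C@@](C)(O)CC[C@H]2[C@H]1CO[C@@]2(C=O)[C@@H]3COC(C)(C)O3 | intermediate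
21 | diethyl (3-methylbut-2-en-1-yl)phosphonate | CCOP(=O)(CC=C(C)C)OCC | starting material
22 | (1R,4Z,6S,9S,10R)-10-[(4S)-2,2-dimethyl-1,3-dioxolan-4-yl]-6-methyl-2-methylidene-10-[(1E)-4-methylpenta-1,3-dien-1-yl]-11-oxabicyclo[7.3.0]dodec-4-en-6-ol | C=C1C/C=C\[C@@](C)(O)CC[C@H]2[C@H]1CO[C@@]2(/C=C/C=C(C)C)[C@@H]3COC(C)(C)O3 | intermediate
23 | (1S)-1-[(1R,4Z,6S,9S,10R)-6-hydroxy-6-methyl-2-methylidene-10-[(1E)-4-methylpenta-1,3-dien-1-yl]-11-oxabicyclo[7.3.0]dodec-4-en-10-yl]ethane-1,2-diol | C=C1C/C=C\[C@@](C)(O)CC[C@H]2[C@H]1CO[C@@]2(/C=C/C=C(C)C)[C@@H](O)CO | intermediate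
24 | (1R,4Z,6S,9S,10R)-6-hydroxy-6-methyl-2-methylidene-10-[(1E)-4-methylpenta-1,3-dien-1-yl]-11-oxabicyclo[7.3.0]dodec-4-ene-10-carbaldehyde | C=C1C/C=C\[C@@](C)(O)CC[C@H]2[C@H]1CO[C@@]2(/C=C/C=C(C)C)C=O | intermediate
25 | (1R,4Z,6S,9S,10R)-10-(hydroxymethyl)-6-methyl-2-methylidene-10-[(1E)-4-methylpenta-1,3-dien-1-yl]-11-oxabicyclo[7.3.0]dodec-4-en-6-ol | C=C1C/C=C\[C@@](C)(O)CC[C@H]2[C@H]1CO[C@@]2(/C=C/C=C(C)C)CO | intermediate
26 | nonadecanoic acid | CCCCCCCCCCCCCCCCCCC(=O)O | starting material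
27 | [(1R,4Z,6S,9S,10R)-6-hydroxy-6-methyl-2-methylidene-10-[(1E)-4-methylpenta-1,3-dien-1-yl]-11-oxabicyclo[7.3.0]dodec-4-en-10-yl]methyl nonadecanoate (CNP0120482.1) | C=C1C/C=C\[C@@](C)(O)CC[C@H]2[C@H]1CO[C@@]2(/C=C/C=C(C)C)COC(=O)CCCCCCCCCCCCCCCCCC | target

**Total step count:** 16. **Longest linear sequence:** 14 steps (steps 1–4 and 7–16, from (S)-linalool); steps 5–6 make the ketone partner.

**Three steps most likely to fail**

1. Step 7 (proposed new method). The hindered ketone may be attacked with insufficient facial control, for instance if chelation competes with the Felkin–Anh mode, or with the opposite simple diastereoselection. The 5-endo ring closure may also stall at the open adduct or revert by retro-Michael elimination. Fallback with known chemistry, setting out from aldehyde 4 and ketone 10 and returning at oxolane ketone 13: the acetyl group is replaced by a sulfonyl group, for which the two-bond annulation is established. Baylis–Hillman reaction of 4 with phenyl vinyl sulfone (DABCO) would give the hydroxy vinyl sulfone F1, and NBS/Me2S the allylic bromide F2. Zinc-mediated Barbier addition of F2 to 10 would give the open hydroxy vinyl sulfone F3, which KOt-Bu should close by the known 5-endo-trig cyclisation to the 3-(benzenesulfonyl)oxolane F4. Lithiation (n-BuLi, −78 °C) and acylation with N-methoxy-N-methylacetamide would give the keto sulfone F5, and SmI2/MeOH would remove the sulfonyl group to give 13.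

2. Step 11. Intermolecular metathesis (oligomerisation) and alkene migration in the 1,4-diene may outrun closure of the strained nine-membered ring. Fallback, setting out from 13 and returning at 19: the ring is closed at the C3–C4 bond by palladium-catalysed intramolecular α-alkenylation of the methyl ketone instead of at C4=C5 by metathesis. Lemieux–Johnson cleavage of the vinyl group of 13 (OsO4 cat., NaIO4, 2,6-lutidine) would give the α-silyloxy aldehyde F6, and Stork–Zhao olefination (Ph3P=CHI) the (Z)-vinyl iodide F7. Pd2(dba)3/XPhos with LiN(SiMe3)2 at high dilution should then close the bicyclic β,γ-unsaturated ketone F8. Takai–Lombardo methylenation (Zn, CH2Br2, TiCl4) would give the methylidene bis-silyl ether F9, and Bu4NF would give 19.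

3. Step 14. The acid may ionise the tertiary dienyl ether or the tertiary allylic alcohol, or isomerise the diene, before the ketal is cleaved. Fallback, setting out from aldehyde 20 and returning at alcohol 25: the conjugated diene is introduced only after the acid step, by cross-coupling instead of olefination. Takai iodo-olefination of 20 (CHI3, CrCl2, THF) would give the (E)-vinyl iodide acetonide F10, whose ether is far less ionisable, and aqueous acetic acid would then give the vinyl iodide triol F11. NaIO4 would give the vinyl iodide aldehyde F12, reduced in the same flask by NaBH4 to the hydroxymethyl vinyl iodide F13. Suzuki–Miyaura coupling of F13 with 2-methylprop-1-enylboronic acid pinacol ester (Pd(PPh3)4, aqueous K3PO4, THF) would give 25.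

**Further compounds**

F1 | step 7 | (6S)-2-(benzenesulfonyl)-6-methyl-6-(triethylsilyloxy)octa-1,7-dien-3-ol (both C3 epimers) | C=C[C@@](C)(O[Si](CC)(CC)CC)CCC(O)C(=C)S(=O)(=O)c1ccccc1
F2 | step 7 | [(2E,6S)-1-bromo-6-methyl-6-(triethylsilyloxy)octa-2,7-dien-2-yl]sulfonylbenzene | C=C[C@@](C)(O[Si](CC)(CC)CC)CC/C=C(\CBr)S(=O)(=O)c1ccccc1
F3 | step 7 | open hydroxy vinyl sulfone, sulfonyl analogue of 12 | C=C[C@@](C)(O[Si](CC)(CC)CC)CC[C@@H](C(=C)S(=O)(=O)c1ccccc1)[C@](O)(CO[Si](C)(C)C(C)(C)C)[C@@H]2COC(C)(C)O2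
F4 | step 7 | 3-(benzenesulfonyl)oxolane, sulfonyl analogue of 13 | C=C[C@@](C)(O[Si](CC)(CC)CC)CC[C@H]2[C@H](S(=O)(=O)c3ccccc3)CO[C@@]2(CO[Si](C)(C)C(C)(C)C)[C@@H]4COC(C)(C)O4
F5 | step 7 | 3-acetyl-3-(benzenesulfonyl)oxolane keto sulfone (sulfonyl-bearing centre as a mixture) | C=C[C@@](C)(O[Si](CC)(CC)CC)CC[C@H]2C(C(C)=O)(S(=O)(=O)c3ccccc3)CO[C@@]2(CO[Si](C)(C)C(C)(C)C)[C@@H]4COC(C)(C)O4
F6 | step 11 | α-silyloxy aldehyde from cleavage of the vinyl group of 13 | O=C[C@@](C)(O[Si](CC)(CC)CC)CC[C@H]2[C@H](C(C)=O)CO[C@@]2(CO[Si](C)(C)C(C)(C)C)[C@@H]3COC(C)(C)O3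
F7 | step 11 | (Z)-vinyl iodide methyl ketone | I/C=C\[C@@](C)(O[Si](CC)(CC)CC)CC[C@H]2[C@H](C(C)=O)CO[C@@]2(CO[Si](C)(C)C(C)(C)C)[C@@H]3COC(C)(C)O3
F8 | step 11 | bicyclic β,γ-unsaturated ketone (11-oxabicyclo[7.3.0]dodec-4-en-2-one, bis-silyl ether) | O=C1C/C=C\[C@@](C)(O[Si](CC)(CC)CC)CC[C@H]2[C@H]1CO[C@@]2(CO[Si](C)(C)C(C)(C)C)[C@@H]3COC(C)(C)O3
F9 | step 11 | bicyclic methylidene bis-silyl ether (bis-silyl ether of 19) | C=C1C/C=C\[C@@](C)(O[Si](CC)(CC)CC)CC[C@H]2[C@H]1CO[C@@]2(CO[Si](C)(C)C(C)(C)C)[C@@H]3COC(C)(C)O3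
F10 | step 14 | (E)-vinyl iodide acetonide | C=C1C/C=C\[C@@](C)(O)CC[C@H]2[C@H]1CO[C@@]2(/C=C/I)[C@@H]3COC(C)(C)O3
F11 | step 14 | (E)-vinyl iodide triol | C=C1C/C=C\[C@@](C)(O)CC[C@H]2[C@H]1CO[C@@]2(/C=C/I)[C@@H](O)CO
F12 | step 14 | (E)-vinyl iodide aldehyde (not isolated) | C=C1C/C=C\[C@@](C)(O)CC[C@H]2[C@H]1CO[C@@]2(/C=C/I)C=O
F13 | step 14 | hydroxymethyl (E)-vinyl iodide | C=C1C/C=C\[C@@](C)(O)CC[C@H]2[C@H]1CO[C@@]2(/C=C/I)CO
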